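## Structural features

β-Collatolic acid is a diaryl ether of two polyketide-derived C12 halves and has no stereocentre. Ring A is a pentasubstituted benzoic acid: CO2H at C1′, OH at C2′ and C4′, the ether oxygen at C5′ and a 2-oxoheptyl chain at C6′; only C3′ carries hydrogen. The other half is a 6-methoxy-3-pentylisocoumarin (benzene ring B fused to pyranone ring C), bound through the oxygen at C8, peri to the lactone carbonyl C1. The ether oxygen is therefore flanked by two ortho substituents on each ring, and both rings are electron-rich; a direct aryl–oxygen coupling at this position is the real difficulty. Fragile groups are the enol lactone of ring C (opened by hard nucleophiles and aqueous base), the β-resorcylic acid of ring A (loss of CO2 on heating or in strong acid), and the 2-oxoheptyl group ortho to CO2H, which is the open form of a second isocoumarin and can close by cyclodehydration. The two halves are the closed and the open form of the same 2-(2-oxoheptyl)benzoate motif and must be kept distinct throughout. The key step uses the alternating oxygen pattern of ring A (C1′ carboxyl, C2′ OH, C4′ OH, C6′ CH2C=O): it is a folded tetraketide, so the C5′ oxygen can be placed on sp3 carbon C6 of an open 3,5,7-trioxo ester and ring A closed afterwards by forming C1′–C6′ (chain C2–C7).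

## Logic of the disconnections

23 ⇒ 22. The O–allyl bond of the ring A carboxylate is the last bond cleaved in the forward direction. The free β-resorcylic acid is the most labile function of the target, so it stays esterified until a final neutral step. Gain: every earlier acidic or basic operation is run on an ester. Demand: the deallylation must leave ketone, enol lactone and aryl ethers alone, and the allyl acceptor must out-compete the two free phenols.

22 ⇒ 21. The side-chain C=O is traced back to a dioxolane (two C–O bonds). During ring closure the C9 carbonyl must be silent, otherwise the chain can also fold C4 onto C9 or C8 onto C3. The ketone is unmasked before the ester is cleaved, so that the free acid never meets aqueous acid. Demand: hydrolysis that neither cleaves the ester nor lactonises the freed ketone onto it.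

21 ⇒ 19 (key disconnection). The ring bond C1′–C6′ is cut and the arene is unfolded to the open chain (C2–C7 in chain numbering). This turns the crowded diaryl ether into an alkyl aryl ether on sp3 carbon C6 and derives ring A, with carboxyl, both hydroxyls, ether oxygen and side chain, from one linear chain. Gain: one ring, no hindered aryl–oxygen coupling, no later functionalisation of an arene. Demand: a base that induces only the C2→C7 aldol mode and spares lactone, allyl ester and ketal.

19 ⇒ 16 + 17. The ester bond C1–O is cut and C1–C3 are traced back to a dioxinone ring, a masked acylketene. The β-keto ester, the most base-sensitive part of the chain, is thus released only just before the key step and under neutral thermal conditions. Demand: capture of the ketene by 17 must outrun capture by an enol oxygen of the chain.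

16 ⇒ 11 + 15. The C6–C7 bond is cut (Claisen retron). The ether oxygen is already on C6, so one acylation sets up the 2-aryloxy-1,3-diketone, and 15 brings the masked side chain. Demand: a carbanion must be generated at C6 in the presence of the enol lactone, which confines the step to −78 to −40 °C. The reverse order was set aside: attaching the oxygen of 7 to C6 of the complete chain by O–H insertion of a rhodium carbene would place the carbene carbon one carbonyl and one methylene away from the dioxolane oxygen. That arrangement is known to give five-membered oxonium ylides and ring enlargement even when a protic partner is present. Base-mediated displacement at that stage would compete with premature closure of the dioxinone chain.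

11 ⇒ 9 + 10. The C4–C5 bond is cut: γ-acylation of the dienolate of 10. Gain: C1–C4 come from one cheap building block used in excess. Demand: the amide carbonyl of 9 must be attacked in preference to its lactone carbonyl.

9 ⇒ 7 + 8. The alkyl–oxygen bond O–C6 is cut. The bond that later becomes the hindered diaryl ether is thus made by the simplest possible SN2 reaction, at a primary carbon. A halide already carrying the dioxinone was avoided, because its C4–H is a stronger acid than the phenol and would self-condense. Demand: the hydrogen-bonded peri phenol needs a carbonate base in a dipolar solvent.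

7 ⇒ 6 ⇒ 5 ⇒ 2 + 4 (2 ⇒ 1; 4 ⇒ 3). In turn: the C8 O–CH3 bond (chelation-controlled ether cleavage), the lactone bond O2–C1 (enol lactonisation), and the C4–C3 bond (lateral lithiation and acylation). Gain: ring B with the right oxygen pattern is bought as 1. Demand: lactonisation under acid, because base sends the keto ester to a naphthalenediol.

15 ⇒ 14 ⇒ 12 + 13. The amide C–N bond and the two ketal C–O bonds are cut; C7–C9 and the pentyl group come from a commercial β-keto ester. Demand: amide formation faster than enolisation next to the ketal.

## Other disconnections considered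

Alternative 1: Aryne acyl-alkylation. The cut removes C4a–C4 and C8a–C1, the two carbon substituents of ring B, and leaves a ring B aryne already bound through oxygen to a fully protected ring A. In the forward key step CsF releases the aryne from the ortho-silyl aryl triflate A2; the carbanion of dimethyl malonate A3 adds at C4a, the aryl anion at C8a attacks an ester carbonyl, and the four-membered alkoxide fragments to the homophthalate A1.
- In favour: two C–C bonds form in one mild operation, and the aryloxy group next to the triple bond steers the nucleophile to the distal carbon.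
- Better than the chosen plan on one point: the enol lactone is made only afterwards and never meets a strong base, whereas the chosen plan carries it through two low-temperature Claisen condensations.
- Against: A2 already contains the crowded diaryl ether, so the central problem is moved, not solved. Ring A must be built separately and carried as a tribenzyl ketal. A1 must still be turned into the 3-pentyl pyranone with a hexanoyl unit from 3 (acylation, loss of one carboxyl carbon, enol lactonisation) while three ester groups are told apart. The final hydrogenolysis must spare the C3=C4 enol double bond.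
- Comparison: on structure the chosen plan is more economical, since one chain gives ring A with all substituents and the ether oxygen. On mechanism both are polar, well-precedented and free of stereochemical issues (equal). On step economy the alternative needs the synthesis of A2 plus the steps after A1 and should be clearly longer than 14 steps.

Alternative 2: Vinylketene benzannulation. The cut removes C5–C6, C6–C7 and C8–C8a; ring B is grown around the ether oxygen from the aryl ethynyl ether A6 of protected ring A. In the forward key step (Danheiser benzannulation) irradiation of the vinyl diazo keto ester A5 gives a vinylketene by Wolff rearrangement. It adds to A6 in a [2+2] fashion; four-electron ring opening and six-electron electrocyclisation then give the phenol A4.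
- In favour: like the chosen plan, an arene is built onto an oxygen already in place, so no hindered aryl–oxygen coupling is needed (equal on this point).
- Better than the chosen plan on one point: the polarised ynol ether fixes the regiochemistry of the pericyclic cascade more rigidly than a polyketide folding does, and the new phenol appears exactly where the methoxy group is needed.
- Against: a complete, protected ring A is needed first, so ring A still has to be made, and ring B is constructed in addition. The ynol ether must be prepared from a hindered phenol. A diazo compound and photochemistry are required. A4 carries two identical ketal-masked 2-oxoheptyl groups ortho to two esters, of which only the ring B pair may be lactonised; the distinction rests on methyl against tert-butyl ester alone.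
- Comparison: on structure both rings need de novo construction instead of one; on mechanism it is elegant and regiospecific; on step economy it is worse.

Alternative 3: Carboxylate-directed C–H annulation. The cut removes C4a–C4 and O2–C3; the whole pyranone ring is added last to the diaryl ether benzoic acid A8. In the forward key step [Cp*RhCl2]2 (trivalent rhodium; Cp* is pentamethylcyclopentadienyl) with AgSbF6 metallates the only free ortho C–H of A8. The sulfoxonium ylide A9 delivers a rhodium carbene, migratory insertion forms C4a–C4, and cyclodehydration closes O2–C3 to give A7.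
- In favour: it is the shortest construction of ring C, there is a single C–H site and so no regiochemical ambiguity, and the ylide is a bench-stable carbene source.
- Equal or better than the chosen plan: for ring C alone it needs one step against three, and the lactone is formed last.
- Against: A8 contains the diaryl ether, and making it requires SNAr or copper-mediated coupling of a ring A phenol flanked by a benzyloxy group and the ketal side chain. That is the very bond formation the chosen plan avoids. Ring A needs its own synthesis and three benzyl groups. The cationic metal and the acid formed may open the dioxolane. Hydrogenolysis of A7 must spare the enol double bond.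
- Comparison: on mechanism it is equal or better (one well-defined C–H site); on structure it leaves the central difficulty unsolved; overall it is longer than the chosen plan.

Key step: step 12

Remarks. (a) Compounds 1, 3, 8, 10, 12, 13 and 17 are taken to be commercial. (b) 16, 18, 19 and 20 are drawn as keto forms; they are racemic at C6 (20 at two further centres) and largely enolised, and all these centres vanish in 21. (c) The atom mapping of 19 onto 21 (chain C2, C3, C4, C5, C6, C7 to ring C1′, C2′, C3′, C4′, C5′, C6′) was checked against 23; the structures are consistent and needed no correction.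

## Route

Step 1
Reactants: 1 methyl 2,4-dihydroxy-6-methylbenzoate (methyl orsellinate)
Product: 2 methyl 2,4-dimethoxy-6-methylbenzoate
Conditions: MeI (3 equiv), K2CO3, acetone, reflux
Reagents that add atoms: iodomethane, CI
Why: Exhaustive Williamson O-methylation; the chelated 2-OH reacts last and is driven to completion by excess MeI at reflux, and the ester is untouched.

Step 2
Reactants: 3 hexanoyl chloride
Product: 4 N-methoxy-N-methylhexanamide
Conditions: MeNH(OMe)·HCl, Et3N (2.2 equiv), CH2Cl2, 0 °C → rt
Reagents that add atoms: N,O-dimethylhydroxylamine hydrochloride, CNOC.Cl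
Why: Acylation of the amine gives the Weinreb amide, the acyl donor that stops cleanly at the ketone stage in step 3.

Step 3
Reactants: 2 methyl 2,4-dimethoxy-6-methylbenzoate; 4 N-methoxy-N-methylhexanamide
Product: 5 methyl 2,4-dimethoxy-6-(2-oxoheptyl)benzoate
Conditions: LiN(i-Pr)2 (1.2 equiv), THF, −78 °C; then 4, −78 → −40 °C; aq. NH4Cl
Reagents that add atoms: none
Why: Lateral lithiation of the ortho-toluate (the ester stabilises the benzylic anion) and acylation by the Weinreb amide; the chelated tetrahedral adduct prevents double addition and keeps the new ketone out of enolate chemistry until work-up.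

Step 4
Reactants: 5 methyl 2,4-dimethoxy-6-(2-oxoheptyl)benzoate
Product: 6 6,8-dimethoxy-3-pentyl-1H-isochromen-1-one
Conditions: p-TsOH·H2O (0.2 equiv), toluene, reflux, removal of MeOH
Reagents that add atoms: none
Why: Acid-catalysed enol lactonisation: the ketone enol oxygen attacks the neighbouring ester carbonyl (6-exo-trig) and methanol is lost; acid is chosen over base so that the rival carbon acylation to a naphthalene-1,3-diol is avoided.

Step 5
Reactants: 6 6,8-dimethoxy-3-pentyl-1H-isochromen-1-one
Product: 7 8-hydroxy-6-methoxy-3-pentyl-1H-isochromen-1-one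
Conditions: BCl3 (1.2 equiv), CH2Cl2, −78 → 0 °C; then H2O
Reagents that add atoms: none
Why: Chelation-controlled ether cleavage: BCl3 binds between the lactone carbonyl and the peri methoxy oxygen, so only the C8 methyl ether is removed and the C6 ether and the lactone remain.

Step 6
Reactants: 7 8-hydroxy-6-methoxy-3-pentyl-1H-isochromen-1-one; 8 2-chloro-N-methoxy-N-methylacetamide
Product: 9 N-methoxy-2-[(6-methoxy-1-oxo-3-pentyl-1H-isochromen-8-yl)oxy]-N-methylacetamide
Conditions: Cs2CO3 (1.5 equiv), NaI (0.1 equiv), DMF, 60 °C
Reagents that add atoms: none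
Why: Williamson ether synthesis at a primary α-chloro amide, an electrophile with no C–H acid that could compete with the phenol; Cs2CO3 in DMF breaks the phenol–carbonyl hydrogen bond and Finkelstein exchange with iodide speeds the SN2 step. This makes, on sp3 carbon, the C–O bond that later becomes the hindered diaryl ether.

Step 7
Reactants: 10 2,2,6-trimethyl-4H-1,3-dioxin-4-one; 9 N-methoxy-2-[(6-methoxy-1-oxo-3-pentyl-1H-isochromen-8-yl)oxy]-N-methylacetamide
Product: 11 6-{3-[(6-methoxy-1-oxo-3-pentyl-1H-isochromen-8-yl)oxy]-2-oxopropyl}-2,2-dimethyl-4H-1,3-dioxin-4-one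
Conditions: 10 (2.2 equiv), LiN(SiMe3)2 (2.2 equiv), THF, −78 °C; then 9, −78 → −30 °C; AcOH
Reagents that add atoms: none
Why: Vinylogous Claisen condensation: the lithium dienolate of the dioxinone is acylated at its γ-carbon by the Weinreb amide, whose N-methoxy chelate holds the adduct until the acidic quench; the excess of cheap dienolate covers any proton transfer from the α-aryloxy methylene. The lactone carbonyl, an aroyl ester with two oxygen donors ortho and para, is far less electrophilic than the amide at these temperatures.

Step 8
Reactants: 12 ethyl 3-oxooctanoate; 13 ethane-1,2-diol (ethylene glycol)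
Product: 14 ethyl 2-(2-pentyl-1,3-dioxolan-2-yl)acetate
Conditions: p-TsOH·H2O (cat.), toluene, reflux, Dean–Stark
Reagents that add atoms: none
Why: Acid-catalysed ketalisation with azeotropic removal of water; the ketone of the β-keto ester reacts and the ester is retained.

Step 9
Reactants: 14 ethyl 2-(2-pentyl-1,3-dioxolan-2-yl)acetate
Product: 15 N-methoxy-N-methyl-2-(2-pentyl-1,3-dioxolan-2-yl)acetamide
Conditions: MeNH(OMe)·HCl (1.5 equiv), i-PrMgCl (3 equiv), THF, −20 → 0 °C
Reagents that add atoms: N,O-dimethylhydroxylamine hydrochloride, CNOC.Cl
Why: Direct ester-to-Weinreb-amide exchange by the chloromagnesium amide made in the flask; at −20 °C amide formation is faster than enolisation next to the ketal, so the dioxolane is not opened by β-elimination.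

Step 10
Reactants: 11 6-{3-[(6-methoxy-1-oxo-3-pentyl-1H-isochromen-8-yl)oxy]-2-oxopropyl}-2,2-dimethyl-4H-1,3-dioxin-4-one; 15 N-methoxy-N-methyl-2-(2-pentyl-1,3-dioxolan-2-yl)acetamide
Product: 16 6-{3-[(6-methoxy-1-oxo-3-pentyl-1H-isochromen-8-yl)oxy]-2,4-dioxo-5-(2-pentyl-1,3-dioxolan-2-yl)pentyl}-2,2-dimethyl-4H-1,3-dioxin-4-one
Conditions: LiN(i-Pr)2 (2.1 equiv), THF, −78 °C, 20 min; then 15 (1.5 equiv), −78 → −40 °C; AcOH, −78 °C
Reagents that add atoms: none
Why: Crossed Claisen acylation of a keto-dioxinone 1,3-dianion: the second, less stabilised carbanion at C6 is the more nucleophilic site and takes the acyl group of the Weinreb amide, giving the 2-aryloxy-1,3-diketone; the new centre at C6 is racemic and enolisable and is lost in step 12. The lactone carbonyl is held coplanar with ring B, so the tethered C6 carbanion cannot reach its π* orbital in a five-membered transition state, and the low temperature keeps intermolecular attack slow.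

Step 11
Reactants: 16 6-{3-[(6-methoxy-1-oxo-3-pentyl-1H-isochromen-8-yl)oxy]-2,4-dioxo-5-(2-pentyl-1,3-dioxolan-2-yl)pentyl}-2,2-dimethyl-4H-1,3-dioxin-4-one; 17 prop-2-en-1-ol (allyl alcohol)
Product: 19 prop-2-enyl 6-[(6-methoxy-1-oxo-3-pentyl-1H-isochromen-8-yl)oxy]-3,5,7-trioxo-8-(2-pentyl-1,3-dioxolan-2-yl)octanoate, via acylketene 18 (not isolated)
Conditions: 17 (5 equiv), toluene, 110 °C; evaporation, used crude
Reagents that add atoms: none
Why: Thermal retro-[4+2] fragmentation of the dioxinone releases acetone and an acylketene, which allyl alcohol captures as the β-keto ester; no acid or base is present, so the chain does not yet cyclise and ketal and lactone survive.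

Step 12
Reactants: 19 prop-2-enyl 6-[(6-methoxy-1-oxo-3-pentyl-1H-isochromen-8-yl)oxy]-3,5,7-trioxo-8-(2-pentyl-1,3-dioxolan-2-yl)octanoate
Product: 21 prop-2-enyl 2,4-dihydroxy-5-[(6-methoxy-1-oxo-3-pentyl-1H-isochromen-8-yl)oxy]-6-[(2-pentyl-1,3-dioxolan-2-yl)methyl]benzoate, via cyclic aldol adduct 20 (not isolated)
Conditions: Et3N, CH2Cl2, 0 °C → rt; then dilute aq. citric acid
Reagents that add atoms: none
Why: Triethylamine deprotonates the chain reversibly; the C2 carbanion of the β-keto ester adds to the C7 ketone in a 6-(enolexo)-exo-trig aldol reaction and forms C2–C7 (C1′–C6′ of ring A), giving 20. E1cB loss of water across C2–C7 and enolisation of the C3 and C5 carbonyl groups then give the benzene ring; this aromatisation is irreversible and pulls the preceding equilibria forward. The closest known reaction type is the biomimetic aldol aromatisation of 3,5,7-triketo esters, made from diketo-dioxinones, to 6-substituted β-resorcylates. One ring is closed, the six-membered carbocycle, in the exo-trig mode, and no stereocentre remains because C6 and the transient carbinol carbon C7 both become sp2. The step needs carbon selectivity and the C2→C7 regiochemistry: the dioxolane removes C9 as an acceptor (no C4→C9 closure), C8 is the least acidic and a neopentyl-type methylene (no C8→C3 closure), and attack from C6 on the ester C1 or on the lactone carbonyl gives non-enolisable quaternary adducts that revert. Closure through an enol oxygen to pyranones is the main rival; it is held back by the weak amine base in an aprotic solvent at or below room temperature, conditions under which carbon aldol closure is the known course for triketo esters. The aryloxy group on C6 is not β to any carbanion and cannot be eliminated, and the enol lactone and allyl ester are inert to triethylamine.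

Step 13
Reactants: 21 prop-2-enyl 2,4-dihydroxy-5-[(6-methoxy-1-oxo-3-pentyl-1H-isochromen-8-yl)oxy]-6-[(2-pentyl-1,3-dioxolan-2-yl)methyl]benzoate
Product: 22 prop-2-enyl 2,4-dihydroxy-5-[(6-methoxy-1-oxo-3-pentyl-1H-isochromen-8-yl)oxy]-6-(2-oxoheptyl)benzoate
Conditions: 2 M aq. HCl–THF (1:4), rt
Reagents that add atoms: water, O
Why: Acid-catalysed ketal hydrolysis (oxocarbenium ion, hemiketal, loss of ethylene glycol); allyl ester and enol lactone are stable to dilute aqueous acid at room temperature, and because the carboxyl group is still esterified neither decarboxylation nor cyclodehydration to a second isocoumarin can start from a free acid.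

Step 14
Reactants: 22 prop-2-enyl 2,4-dihydroxy-5-[(6-methoxy-1-oxo-3-pentyl-1H-isochromen-8-yl)oxy]-6-(2-oxoheptyl)benzoate
Product: 23 2,4-dihydroxy-5-[(6-methoxy-1-oxo-3-pentyl-1H-isochromen-8-yl)oxy]-6-(2-oxoheptyl)benzoic acid (β-collatolic acid)
Conditions: Pd(PPh3)4 (5 mol %), morpholine (5 equiv), THF, rt; then cold 0.5 M aq. citric acid
Reagents that add atoms: none
Why: Tsuji–Trost deallylation: zerovalent palladium ionises the allyl ester to a π-allyl complex and the carboxylate, and morpholine traps the allyl fragment faster than the phenols can; the conditions are neutral and at room temperature, which the β-resorcylic acid, the ketone and the lactone tolerate.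

## Compound list

1 | methyl 2,4-dihydroxy-6-methylbenzoate (methyl orsellinate) | COC(=O)c1c(C)cc(O)cc1O | starting material
2 | methyl 2,4-dimethoxy-6-methylbenzoate | COC(=O)c1c(C)cc(OC)cc1OC | intermediate
3 | hexanoyl chloride | CCCCCC(=O)Cl | starting material
4 | N-methoxy-N-methylhexanamide | CCCCCC(=O)N(C)OC | intermediate
5 | methyl 2,4-dimethoxy-6-(2-oxoheptyl)benzoate | COC(=O)c1c(CC(=O)CCCCC)cc(OC)cc1OC | intermediate
6 | 6,8-dimethoxy-3-pentyl-1H-isochromen-1-one | CCCCCc1cc2cc(OC)cc(OC)c2c(=O)o1 | intermediate
7 | 8-hydroxy-6-methoxy-3-pentyl-1H-isochromen-1-one | CCCCCc1cc2cc(OC)cc(O)c2c(=O)o1 | intermediate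
8 | 2-chloro-N-methoxy-N-methylacetamide | CON(C)C(=O)CCl | starting material
9 | N-methoxy-2-[(6-methoxy-1-oxo-3-pentyl-1H-isochromen-8-yl)oxy]-N-methylacetamide | CON(C)C(=O)COc1cc(OC)cc2cc(CCCCC)oc(=O)c12 | intermediate
10 | 2,2,6-trimethyl-4H-1,3-dioxin-4-one | CC1=CC(=O)OC(C)(C)O1 | starting material
11 | 6-{3-[(6-methoxy-1-oxo-3-pentyl-1H-isochromen-8-yl)oxy]-2-oxopropyl}-2,2-dimethyl-4H-1,3-dioxin-4-one | CC1(C)OC(=O)C=C(CC(=O)COc2cc(OC)cc3cc(CCCCC)oc(=O)c23)O1 | intermediate
12 | ethyl 3-oxooctanoate | CCCCCC(=O)CC(=O)OCC | starting material
13 | ethane-1,2-diol (ethylene glycol) | OCCO | starting material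
14 | ethyl 2-(2-pentyl-1,3-dioxolan-2-yl)acetate | CCCCCC1(CC(=O)OCC)OCCO1 | intermediate
15 | N-methoxy-N-methyl-2-(2-pentyl-1,3-dioxolan-2-yl)acetamide | CCCCCC1(CC(=O)N(C)OC)OCCO1 | intermediate
16 | 6-{3-[(6-methoxy-1-oxo-3-pentyl-1H-isochromen-8-yl)oxy]-2,4-dioxo-5-(2-pentyl-1,3-dioxolan-2-yl)pentyl}-2,2-dimethyl-4H-1,3-dioxin-4-one (racemic) | CC1(C)OC(=O)C=C(CC(=O)C(Oc2cc(OC)cc3cc(CCCCC)oc(=O)c23)C(=O)CC2(CCCCC)OCCO2)O1 | intermediate
17 | prop-2-en-1-ol (allyl alcohol) | C=CCO | starting material
18 | acylketene 6-[(6-methoxy-1-oxo-3-pentyl-1H-isochromen-8-yl)oxy]-3,5,7-trioxo-8-(2-pentyl-1,3-dioxolan-2-yl)oct-1-en-1-one (racemic) | O=C=CC(=O)CC(=O)C(Oc1cc(OC)cc2cc(CCCCC)oc(=O)c12)C(=O)CC1(CCCCC)OCCO1 | intermediate (not isolated)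
19 | prop-2-enyl 6-[(6-methoxy-1-oxo-3-pentyl-1H-isochromen-8-yl)oxy]-3,5,7-trioxo-8-(2-pentyl-1,3-dioxolan-2-yl)octanoate (racemic) | C=CCOC(=O)CC(=O)CC(=O)C(Oc1cc(OC)cc2cc(CCCCC)oc(=O)c12)C(=O)CC1(CCCCC)OCCO1 | intermediate
20 | prop-2-enyl 2-hydroxy-3-[(6-methoxy-1-oxo-3-pentyl-1H-isochromen-8-yl)oxy]-4,6-dioxo-2-[(2-pentyl-1,3-dioxolan-2-yl)methyl]cyclohexane-1-carboxylate (mixture of stereoisomers) | C=CCOC(=O)C1C(=O)CC(=O)C(Oc2cc(OC)cc3cc(CCCCC)oc(=O)c23)C1(O)CC1(CCCCC)OCCO1 | intermediate (not isolated)
21 | prop-2-enyl 2,4-dihydroxy-5-[(6-methoxy-1-oxo-3-pentyl-1H-isochromen-8-yl)oxy]-6-[(2-pentyl-1,3-dioxolan-2-yl)methyl]benzoate | C=CCOC(=O)c1c(O)cc(O)c(Oc2cc(OC)cc3cc(CCCCC)oc(=O)c23)c1CC1(CCCCC)OCCO1 | intermediate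
22 | prop-2-enyl 2,4-dihydroxy-5-[(6-methoxy-1-oxo-3-pentyl-1H-isochromen-8-yl)oxy]-6-(2-oxoheptyl)benzoate | C=CCOC(=O)c1c(O)cc(O)c(Oc2cc(OC)cc3cc(CCCCC)oc(=O)c23)c1CC(=O)CCCCC | intermediate
23 | 2,4-dihydroxy-5-[(6-methoxy-1-oxo-3-pentyl-1H-isochromen-8-yl)oxy]-6-(2-oxoheptyl)benzoic acid (β-collatolic acid) | CCCCCC(=O)Cc1c(Oc2cc(OC)cc3cc(CCCCC)oc(=O)c23)c(O)cc(O)c1C(=O)O | target

## Step count and least certain steps

Total step count: 14. Longest linear sequence: 11 steps (1, 3, 4, 5, 6, 7, 10, 11, 12, 13, 14).

Step 12 (key step). Most likely to go wrong: the chain closes through an enol oxygen instead of carbon (pyranone formation), or the aldol stalls before dehydration, because the enolised aryloxy diketone lowers the electrophilicity of C7. Fallback: ring A is closed one stage earlier, with the dioxinone dienolate as the nucleophile. It sets out from 16. Et3N in CH2Cl2 should bring about aldol closure, dehydration and aromatisation to 7-hydroxy-6-[(6-methoxy-1-oxo-3-pentyl-1H-isochromen-8-yl)oxy]-2,2-dimethyl-5-[(2-pentyl-1,3-dioxolan-2-yl)methyl]-4H-1,3-benzodioxin-4-one F1. Allyl alcohol 17 with a catalytic amount of its sodium alkoxide (from NaH) then opens the acylal carbonyl with loss of acetone and rejoins the route at 21. The alkoxide must be kept catalytic and cold so that the enol lactone is not opened.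

Step 10. Most likely to go wrong: intramolecular acyl transfer, in which the C6 carbanion of the dianion attacks the lactone carbonyl; or proton transfer from 15 to the dianion followed by β-elimination that opens the dioxolane. Fallback: the ether oxygen is attached last, by displacement at C6 of the complete chain, so that no carbanion is ever formed next to the aryloxy group and the isocoumarin never meets LiN(i-Pr)2. It sets out from 10. The lithium dienolate (LiN(SiMe3)2, THF, −78 °C) is acylated with chloroacetyl chloride to 6-(3-chloro-2-oxopropyl)-2,2-dimethyl-4H-1,3-dioxin-4-one F2. Its dianion (LiN(i-Pr)2, 2 equiv) is acylated with 15 to 6-[3-chloro-2,4-dioxo-5-(2-pentyl-1,3-dioxolan-2-yl)pentyl]-2,2-dimethyl-4H-1,3-dioxin-4-one F3. The caesium phenolate of 7 (Cs2CO3, MeCN, 0 °C) then displaces the activated secondary chloride by SN2, and the route is rejoined at 16. The weak point of this detour is base-induced closure of the dioxinone chain, hence the low temperature and short contact time.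

Step 7. Most likely to go wrong: stalling through proton transfer from the α-aryloxy methylene of 9 to the dienolate, or self-condensation of the dienolate during the warming that the amide needs. Fallback: the two-carbon unit is brought in as an acid chloride, which should acylate the dienolate within minutes at −78 °C. It sets out from 7. Alkylation with tert-butyl bromoacetate (K2CO3, DMF) gives tert-butyl 2-[(6-methoxy-1-oxo-3-pentyl-1H-isochromen-8-yl)oxy]acetate F4. CF3CO2H cleaves the ester to 2-[(6-methoxy-1-oxo-3-pentyl-1H-isochromen-8-yl)oxy]acetic acid F5. Oxalyl chloride gives 2-[(6-methoxy-1-oxo-3-pentyl-1H-isochromen-8-yl)oxy]acetyl chloride F6, which is added to the preformed lithium dienolate of 10; the route is rejoined at 11.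

Step 14. Most likely to go wrong: O-allylation of the free phenols by the π-allyl palladium intermediate, slow aminolysis of the enol lactone by morpholine, or loss of CO2 from the β-resorcylic acid during work-up. Fallback: an ester that needs neither palladium nor an amine. It sets out from 16, which is heated with tert-butanol (toluene, 110 °C, via 18) to give tert-butyl 6-[(6-methoxy-1-oxo-3-pentyl-1H-isochromen-8-yl)oxy]-3,5,7-trioxo-8-(2-pentyl-1,3-dioxolan-2-yl)octanoate F7. Et3N closes ring A to tert-butyl 2,4-dihydroxy-5-[(6-methoxy-1-oxo-3-pentyl-1H-isochromen-8-yl)oxy]-6-[(2-pentyl-1,3-dioxolan-2-yl)methyl]benzoate F8. CF3CO2H–H2O–CH2Cl2 at 0 °C then removes the tert-butyl ester and the dioxolane in one operation and reaches 23 directly. This is one step shorter, but the free keto acid is exposed to acid and must be kept cold and brief to avoid cyclodehydration; for that reason it is the fallback and not the main plan.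

## Further compounds

F1 | step 12 | 7-hydroxy-6-[(6-methoxy-1-oxo-3-pentyl-1H-isochromen-8-yl)oxy]-2,2-dimethyl-5-[(2-pentyl-1,3-dioxolan-2-yl)methyl]-4H-1,3-benzodioxin-4-one | CC1(C)OC(=O)c2c(CC3(CCCCC)OCCO3)c(Oc3cc(OC)cc4cc(CCCCC)oc(=O)c34)c(O)cc2O1
F2 | step 10 | 6-(3-chloro-2-oxopropyl)-2,2-dimethyl-4H-1,3-dioxin-4-one | CC1(C)OC(=O)C=C(CC(=O)CCl)O1
F3 | step 10 | 6-[3-chloro-2,4-dioxo-5-(2-pentyl-1,3-dioxolan-2-yl)pentyl]-2,2-dimethyl-4H-1,3-dioxin-4-one | CC1(C)OC(=O)C=C(CC(=O)C(Cl)C(=O)CC2(CCCCC)OCCO2)O1
F4 | step 7 | tert-butyl 2-[(6-methoxy-1-oxo-3-pentyl-1H-isochromen-8-yl)oxy]acetate | CC(C)(C)OC(=O)COc1cc(OC)cc2cc(CCCCC)oc(=O)c12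
F5 | step 7 | 2-[(6-methoxy-1-oxo-3-pentyl-1H-isochromen-8-yl)oxy]acetic acid | OC(=O)COc1cc(OC)cc2cc(CCCCC)oc(=O)c12
F6 | step 7 | 2-[(6-methoxy-1-oxo-3-pentyl-1H-isochromen-8-yl)oxy]acetyl chloride | ClC(=O)COc1cc(OC)cc2cc(CCCCC)oc(=O)c12
F7 | step 14 | tert-butyl 6-[(6-methoxy-1-oxo-3-pentyl-1H-isochromen-8-yl)oxy]-3,5,7-trioxo-8-(2-pentyl-1,3-dioxolan-2-yl)octanoate | CC(C)(C)OC(=O)CC(=O)CC(=O)C(Oc1cc(OC)cc2cc(CCCCC)oc(=O)c12)C(=O)CC1(CCCCC)OCCO1
F8 | step 14 | tert-butyl 2,4-dihydroxy-5-[(6-methoxy-1-oxo-3-pentyl-1H-isochromen-8-yl)oxy]-6-[(2-pentyl-1,3-dioxolan-2-yl)methyl]benzoate | CC(C)(C)OC(=O)c1c(O)cc(O)c(Oc2cc(OC)cc3cc(CCCCC)oc(=O)c23)c1CC1(CCCCC)OCCO1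
A1 | alternative 1 | benzyl 2,4-bis(benzyloxy)-5-[5-methoxy-2-(methoxycarbonyl)-3-(2-methoxy-2-oxoethyl)phenoxy]-6-[(2-pentyl-1,3-dioxolan-2-yl)methyl]benzoate | CCCCCC1(Cc2c(Oc3cc(OC)cc(CC(=O)OC)c3C(=O)OC)c(OCc3ccccc3)cc(OCc3ccccc3)c2C(=O)OCc2ccccc2)OCCO1
A2 | alternative 1 | benzyl 2,4-bis(benzyloxy)-5-[5-methoxy-3-{[(trifluoromethyl)sulfonyl]oxy}-2-(trimethylsilyl)phenoxy]-6-[(2-pentyl-1,3-dioxolan-2-yl)methyl]benzoate | COc1cc(OS(=O)(=O)C(F)(F)F)c([Si](C)(C)C)c(Oc2c(CC3(CCCCC)OCCO3)c(C(=O)OCc3ccccc3)c(OCc3ccccc3)cc2OCc2ccccc2)c1
A3 | alternative 1 | dimethyl malonate | COC(=O)CC(=O)OC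
A4 | alternative 2 | tert-butyl 5-{5-hydroxy-2-(methoxycarbonyl)-3-[(2-pentyl-1,3-dioxolan-2-yl)methyl]phenoxy}-2,4-bis(methoxymethoxy)-6-[(2-pentyl-1,3-dioxolan-2-yl)methyl]benzoate | CCCCCC1(Cc2cc(O)cc(Oc3c(CC4(CCCCC)OCCO4)c(C(=O)OC(C)(C)C)c(OCOC)cc3OCOC)c2C(=O)OC)OCCO1
A5 | alternative 2 | methyl 2-diazo-4-methylidene-3-oxo-5-(2-pentyl-1,3-dioxolan-2-yl)pentanoate | COC(=O)C(=[N+]=[N-])C(=O)C(=C)CC1(CCCCC)OCCO1
A6 | alternative 2 | tert-butyl 5-(ethynyloxy)-2,4-bis(methoxymethoxy)-6-[(2-pentyl-1,3-dioxolan-2-yl)methyl]benzoate | C#COc1c(CC2(CCCCC)OCCO2)c(C(=O)OC(C)(C)C)c(OCOC)cc1OCOC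
A7 | alternative 3 | benzyl 2,4-bis(benzyloxy)-5-[(6-methoxy-1-oxo-3-pentyl-1H-isochromen-8-yl)oxy]-6-[(2-pentyl-1,3-dioxolan-2-yl)methyl]benzoate | CCCCCC1(Cc2c(Oc3cc(OC)cc4cc(CCCCC)oc(=O)c34)c(OCc3ccccc3)cc(OCc3ccccc3)c2C(=O)OCc2ccccc2)OCCO1
A8 | alternative 3 | 2-{4,6-bis(benzyloxy)-3-[(benzyloxy)carbonyl]-2-[(2-pentyl-1,3-dioxolan-2-yl)methyl]phenoxy}-4-methoxybenzoic acid | COc1ccc(C(=O)O)c(Oc2c(CC3(CCCCC)OCCO3)c(C(=O)OCc3ccccc3)c(OCc3ccccc3)cc2OCc2ccccc2)c1
A9 | alternative 3 | 1-[dimethyl(oxo)-λ6-sulfanylidene]heptan-2-one | CCCCCC(=O)C=S(C)(C)=O
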